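The runs are calculated from invented constants.

In a one-step world the starting complex would turn into complex with one exchanged and stay there. Cedar and alder instead rise and then fall, so a further step follows.

the same everywhere: starting complex 0.020 M
- elm: incoming ligand 0.023 M; run made earlier
- cedar: incoming ligand 0.050 M; run made earlier
- alder: incoming ligand 0.082 M; run made earlier
- Tuesday's: incoming ligand 0.0900 M; time 12 min
- Sunday's: incoming ligand 0.0300 M; time 12 min

- elm (time / min: complex with one exchanged / %): 1.50: 20.0; 3.00: 29.8; 5.00: 36.8; 6.00: 38.6
- cedar (time / min: complex with one exchanged / %): 1.50: 32.9; 3.00: 42.0; 5.00: 41.6; 6.00: 38.5
- alder (time / min: complex with one exchanged / %): 1.50: 40.8; 3.00: 41.1; 5.00: 35.9; 6.00: 31.8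

(scatter of a reading: 0.5 percentage points)

- the analysis behind the earlier runs scatters by 0.5 percentage points, standard deviation
- a reading or a percentage of complex with one exchanged counts all its forms, free or not

* which of the two there is more of at the end, Tuesday's (complex with one exchanged / complex with three exchanged)
* which of the two there is more of at the end, Sunday's (complex with one exchanged / complex with three exchanged)
* complex with one exchanged at the end, in percent of the starting complex charged, Tuesday's
* complex with one exchanged at the end, in percent of the starting complex charged, Sunday's

I reckon this as a ladder of two rungs, taking [incoming ligand] at its charge, a pseudo-first-order view. The first rung is the rise: elm's first reading gives 6.47 /M/min. The second rung is the fall coefficient, the logarithmic drop of complex with one exchanged per minute between the last two readings, divided by the ligand charged. It reads 1.48 /M/min in alder and 1.55 /M/min in cedar. Equal rungs would make the ratio of these one; the readings give 4.37.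

In Tuesday's flask the rise has a half-life of 1.19 min and the fall 5.21 min, shorter than the time allowed, so I expect complex with three exchanged to lead. Extending the cedar and alder readings along the ligand charge gives 30.1 % at 6.00 min, and the fall then leaves 13.6 %. In Sunday's flask the fall half-life of 15.6 min is longer than the time allowed, so I expect complex with one exchanged to lead, near elm's last reading of 38.6 %.

The forecast says complex with three exchanged at 13 % of complex with one exchanged for Tuesday's, and complex with one exchanged at 42 % for Sunday's. Its ground differs from mine, with B as complex with one exchanged: “So B's onward step appears to saturate”.

    starting complex + incoming ligand ⇌ leaving ligand + complex with one exchanged (K = 0.752, k = 0.139 /M/s)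
    complex with one exchanged + incoming ligand ⇌ leaving ligand + complex with two exchanged (K = 15.5, k = 0.182 /M/s)
    complex with two exchanged + incoming ligand ⇌ leaving ligand + complex with three exchanged (K = 0.875, k = 0.356 /M/s)
    complex with one exchanged ⇌ isomer of the product (K = 2.30, k = 0.00211 /s)
    starting complex + complex with one exchanged ⇌ idle adduct, settled at all times (K = 1540 /M)

Tuesday's flask ends with 17.0 % of complex with one exchanged against 32.8 % of complex with three exchanged. Sunday's ends with 37.2 % against 5.14 %, so the forecast stands on all four. Starting from Tuesday's own 30.1 % at 6.00 min, the fall coefficient gives 13.5 %, less than the flask holds. A neighbour like Sunday's but charged with 0.075 M of incoming ligand reckons from 33.3 % down to 17.1 %; it holds 21.5 % of complex with one exchanged and 26.1 % of complex with three exchanged.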